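## The problem

Garcinisidone E (23) is a depsidone. Rings A and B are joined twice, by a diaryl ether oxygen and by an aryl ester, so that a seven-membered dioxepinone (ring C) lies between them; ring B also carries a fused 2,2-dimethyl-2H-pyran. There is no stereocentre, so the whole difficulty is regiochemical. Ring A is hexasubstituted in the order C-prenyl, OH, C-prenyl, O-aryl, C(=O)O, OH, and its ether carbon is flanked by a prenyl group and the carboxyl carbon, which makes a late ether-forming coupling on a preformed ring A unattractive. Ring B is a 1,2,4,5-tetraoxygenated benzene whose four oxygens must be told apart (lactone oxygen, ether oxygen, free hydroxyl, pyran oxygen), with the pyran fused at the one free carbon next to the lactone oxygen. The groups that limit the reagents are the two prenyl groups ortho to phenols (chroman formation with acid, epoxidation), the chromene olefin (acid, peracids, hydrogenation), the aryl lactone (opened by alkoxides) and, once deprotected, the ring B hydroquinone (air oxidation). The enabling feature is that the carboxyl-bearing and aryloxy-bearing carbons of ring A are neighbours, like the α- and β-carbons of a 3-aryloxypropiolate. The other four ring A carbons (C–OH, C-prenyl, C–OH, C-prenyl) have the oxidation pattern of C1 to C4 of a 2,4-diprenylated acetoacetate.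

## Retrosynthesis

**Lactone, 23 to 21.** The acyl C–O bond between the ring A carboxyl carbon and the oxygen on C5 of the chromene is cut first, giving seco acid 21. Cutting the ether instead would leave a depside and demand an aryl–oxygen bond at the most hindered carbon of a fully substituted ring. The ester closure is intramolecular, and only one hydroxyl of 21 can reach the carboxyl carbon. The forward reaction must be neutral and dilute: a carbodiimide lactonisation.

**Allyl groups, 21 to 20.** The carboxyl group and the two ring B hydroxyls are carried as an allyl ester and two allyl ethers, so one zerovalent palladium step frees all three. An allyl ester is preferred to a methyl ester for two reasons. Base-promoted closure from a methyl ester would run against the known ease with which depsidones are opened by methanol and base. Hydrolysis of a 2,6-disubstituted methyl benzoate would need conditions that the prenyl groups would not survive.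

**Ring A, 20 to 17 and 11 (key cut).** Two ring A bonds are cut: C(OH)–C(CO2allyl) and C(prenyl)–C(OAr). This divides ring A into a two-carbon unit, the alkyne of allyl 3-aryloxypropiolate 11, and a four-carbon unit, the 2,4-diprenyl 1-methoxy-1,3-bis(trimethylsilyloxy)butadiene 17. Against stepwise substitution of a phloroglucinol, this cut delivers all six substituents in one operation with the diaryl ether already present. The precursors are an acyclic diene and an alkynoate on an otherwise finished ring B. The forward reaction must show one regiochemistry (nucleophilic diene terminus to the oxygen-bearing alkyne carbon) and must aromatise by loss of methanol.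

**Alkynoate, 11 to 8 to 7.** The C(sp)–CO2allyl bond is cut to a lithium aryloxyacetylide and allyl chloroformate, and the acetylide is traced to the (E)-1,2-dichlorovinyl ether 8 of phenol 7. Trichloroethylene thus supplies both alkyne carbons, and the only demand on ring B is one free phenol at C6 of the chromene.

**Ring B phenol, 7 to 5 to 4 to 1 and 2.** The C6 hydroxyl of 7 is traced to a formyl group (Dakin oxidation of 5). The two allyl ethers come from diol 4, and the pyran ring of 4 comes from condensation of 2,4,5-trihydroxybenzaldehyde 1 with 3-methylbut-2-enal 2. The aldehyde serves three purposes: it directs the annulation to C3, keeps the 2-hydroxyl out of the cyclisation by hydrogen bonding, and then becomes the fourth oxygen. No selective protection among the three hydroxyls of 1 is needed.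

**Diene, 17 to 16 to 15 to 14 to 12 and 13.** The two silyl groups are removed in turn (17 to 16 to 15), and both prenyl groups are cut from β-keto ester 15. The C4 prenyl is introduced through the dianion of methyl acetoacetate 12 (giving 14) and the C2 prenyl through the mono-enolate, both with prenyl bromide 13. The prenyl groups are thus in place from the start and never have to be attached to an arene.

## Roads not taken

**Alternative 1:** The two ring A side chains are cut from a finished depsidone. The bis(allyl ether) A2 of the ring A hydroxyls would be heated so that both allyl groups move to the two free ring A carbons, giving diallyl depsidone A1. Olefin cross-metathesis with 2-methyl-2-butene (second-generation Grubbs catalyst) would then turn allyl into prenyl.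
- Merits: the aromatic Claisen rearrangement is dependable, both free carbons end up allylated whichever ortho or para pathway each group takes, and no untested dienophile is involved. In reliability of the C–C bond formation this road is better than the chosen one.
- Weak points: A2 still needs a depsidone core made by a copper-mediated Ullmann ether coupling and a lactonisation. The rearrangement exposes lactone and chromene to about 180–200 °C. The metathesis must spare the chromene olefin. The ring B hydroxyl needs its own protection.
- Comparison: the step count is similar or slightly higher. The chosen plan offers convergence, prenyl groups that are native from prenyl bromide, and an ether bond that never has to be forged on a crowded arene.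

**Alternative 2:** Ring C is cut back to a pyranoxanthone. Xanthone A4 would be activated at its carbonyl by trimethylsilyl triflate and would add bis(trimethylsilyl) peroxide, and migration of the ring B aryl from carbon to oxygen would give protected depsidone A3.
- Merits: xanthones of this pattern are easy to assemble by classical acylation and cyclisation, and the key step creates both the lactone and the seven-membered ring at once. In brevity this road could beat the chosen plan.
- Weak points: the xanthone carbonyl is a doubly oxygen-conjugated diaryl ketone and a poor electrophile. The wrong aryl group may migrate. An electrophilic peroxide with a silyl triflate meets two prenyl olefins, a chromene and very electron-rich arenes, so epoxidation, cationic cyclisation and quinone formation all compete.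
- Comparison: the chosen plan risks low reactivity in one step but has no comparable chemoselectivity problem. Each of its steps belongs to a reaction class with close analogy.

**Alternative 3:** Ring B is built onto ring A. The (CO)5Cr methoxycarbene complex A6, carrying a dihydropyranyl group, would combine with ring A aryl ethynyl ether A7 and one CO ligand by alkyne insertion, CO insertion and electrocyclisation. The product is racemic diaryl ether A5, with the new phenol next to the aryloxy group.
- Merits: the benzannulation places the aryloxy group next to the new hydroxyl with reliable regiochemistry for a terminal alkyne, which is exactly the pair needed for lactonisation.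
- Weak points: the harder ring A must still be made hexasubstituted by stepwise chemistry before A7 can be prepared. The step uses stoichiometric zerovalent chromium. A5 needs a long endgame: cleavage of an aryl methyl ether and two methoxymethyl ethers under conditions hostile to prenyl groups, then desilylation and dehydration to the chromene.
- Comparison: the chosen plan spends its key step on the more difficult ring and reaches ring B in a few classical steps from a cheap aldehyde. Alternative 3 is better only in the precedent for its ring-forming regiochemistry.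

Key step: step 10

Remark on the chemistry: the enol ether geometries of 16 and 17 and the relative configuration of cycloadduct 18 are left undefined because they are erased on aromatisation. Salts formed from a numbered compound by simple deprotonation (enolates, phenoxides, carboxylates) are treated as that compound.

## Route

Step 1
Reactants: 1 2,4,5-trihydroxybenzaldehyde; 2 3-methylbut-2-enal
Product: 4 5,8-dihydroxy-2,2-dimethyl-2H-chromene-6-carbaldehyde, via ortho-quinone methide 3 (not isolated)
Conditions: ethylenediammonium diacetate (20 mol%), xylene–DMF, 120 °C, Ar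
Reagents that add atoms: none
Why: Amine-salt-catalysed condensation of a resorcinol-type phenol with an enal: Knoevenagel-type attack of C3 of 1 (the only carbon activated by two ortho hydroxyls) on the iminium of 2, loss of water to ortho-quinone methide 3 and oxa-6π electrocyclisation. Closure through the 4-oxygen is expected because the 2-hydroxyl stays in the hydrogen bond to the aldehyde, as in the 2,4-dihydroxybenzaldehyde series; no stereocentre is formed.

Step 2
Reactants: 4 5,8-dihydroxy-2,2-dimethyl-2H-chromene-6-carbaldehyde
Product: 5 5,8-bis(allyloxy)-2,2-dimethyl-2H-chromene-6-carbaldehyde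
Conditions: allyl bromide, K2CO3, DMF, 60 °C
Reagents that add atoms: allyl bromide C=CCBr
Why: Williamson etherification; the 8-hydroxyl reacts first and the chelated 5-hydroxyl follows on warming, so both ring B oxygens that must later be free carry one group that zerovalent palladium removes without acid or base.

Step 3
Reactants: 5 5,8-bis(allyloxy)-2,2-dimethyl-2H-chromene-6-carbaldehyde
Product: 7 5,8-bis(allyloxy)-2,2-dimethyl-2H-chromen-6-ol, via aryl formate 6 (not isolated)
Conditions: 30% H2O2, H2SO4 (cat.), MeOH, 0 °C to rt
Reagents that add atoms: hydrogen peroxide OO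
Why: Acid-catalysed Dakin oxidation (Baeyer–Villiger-type aryl migration in the hydroperoxide adduct of the aldehyde), favoured by the ortho allyloxy and para pyran oxygens; methanol cleaves formate 6 in the flask. Hydrogen peroxide without a peracid is chosen so that the chromene and allyl olefins are not epoxidised.

Step 4
Reactants: 7 5,8-bis(allyloxy)-2,2-dimethyl-2H-chromen-6-ol
Product: 8 5,8-bis(allyloxy)-6-{[(E)-1,2-dichlorovinyl]oxy}-2,2-dimethyl-2H-chromene
Conditions: trichloroethylene, K2CO3, DMF, 70 °C, Ar
Reagents that add atoms: trichloroethylene ClC=C(Cl)Cl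
Why: Base converts trichloroethylene into dichloroacetylene, to which the phenoxide of 7 adds in anti fashion, the established route from phenols to (E)-1,2-dichlorovinyl aryl ethers; allyl ethers and chromene are inert to K2CO3 in DMF.

Step 5
Reactants: 8 5,8-bis(allyloxy)-6-{[(E)-1,2-dichlorovinyl]oxy}-2,2-dimethyl-2H-chromene
Product: 11 allyl 3-{[5,8-bis(allyloxy)-2,2-dimethyl-2H-chromen-6-yl]oxy}prop-2-ynoate, via chloroethynyl ether 9 (not isolated), via lithium aryloxyacetylide 10 (not isolated)
Conditions: n-BuLi (2.2 equiv), THF, −78 to −40 °C; then inverse addition to allyl chloroformate, −78 °C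
Reagents that add atoms: allyl chloroformate C=CCOC(Cl)=O
Why: Established conversion of aryl dichlorovinyl ethers into lithium aryloxyacetylides: the first equivalent of n-butyllithium eliminates HCl to give 9, the second exchanges chlorine for lithium to give 10, which is C-acylated by the chloroformate. Low temperature and inverse addition should suppress metalation of the allyl ethers and double addition.

Step 6
Reactants: 12 methyl acetoacetate; 13 prenyl bromide (1-bromo-3-methylbut-2-ene)
Product: 14 methyl 7-methyl-3-oxooct-6-enoate
Conditions: NaH, THF, 0 °C; n-BuLi, 0 °C; then 13, 0 °C to rt; dilute HCl work-up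
Reagents that add atoms: none
Why: γ-Alkylation of the acetoacetate dianion: the more basic terminal carbanion (C4) is alkylated selectively by the allylic bromide.

Step 7
Reactants: 14 methyl 7-methyl-3-oxooct-6-enoate; 13 prenyl bromide (1-bromo-3-methylbut-2-ene)
Product: 15 methyl 7-methyl-2-(3-methylbut-2-en-1-yl)-3-oxooct-6-enoate (racemic)
Conditions: K2CO3, 13 (1.0 equiv), acetone, reflux
Reagents that add atoms: none
Why: C-Alkylation of the β-keto ester enolate at C2 with a reactive allylic bromide; one equivalent of 13 limits dialkylation. The new stereocentre is racemic and is removed in step 8.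

Step 8
Reactants: 15 methyl 7-methyl-2-(3-methylbut-2-en-1-yl)-3-oxooct-6-enoate (racemic)
Product: 16 methyl 7-methyl-2-(3-methylbut-2-en-1-yl)-3-[(trimethylsilyl)oxy]octa-2,6-dienoate (E/Z mixture at C2=C3)
Conditions: TMSCl, Et3N, toluene, rt
Reagents that add atoms: chlorotrimethylsilane C[Si](C)(C)Cl
Why: Standard O-silylation of a 2-substituted β-keto ester to its 3-silyloxy enoate; the double bond geometry is irrelevant.

Step 9
Reactants: 16 methyl 7-methyl-2-(3-methylbut-2-en-1-yl)-3-[(trimethylsilyl)oxy]octa-2,6-dienoate (E/Z mixture at C2=C3)
Product: 17 1-methoxy-7-methyl-2-(3-methylbut-2-en-1-yl)-1,3-bis[(trimethylsilyl)oxy]octa-1,3,6-triene (enol ether geometries undefined)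
Conditions: LDA, THF, −78 °C; then TMSCl, −78 to 0 °C
Reagents that add atoms: chlorotrimethylsilane C[Si](C)(C)Cl
Why: Kinetic γ-deprotonation of the silyloxy enoate by LDA and O-silylation of the ester dienolate, the standard second stage in the preparation of 1-alkoxy-1,3-bis(silyloxy)butadienes. The moisture-sensitive diene is used crude.

Step 10
Reactants: 17 1-methoxy-7-methyl-2-(3-methylbut-2-en-1-yl)-1,3-bis[(trimethylsilyl)oxy]octa-1,3,6-triene; 11 allyl 3-{[5,8-bis(allyloxy)-2,2-dimethyl-2H-chromen-6-yl]oxy}prop-2-ynoate
Product: 20 allyl 2-{[5,8-bis(allyloxy)-2,2-dimethyl-2H-chromen-6-yl]oxy}-4,6-dihydroxy-3,5-bis(3-methylbut-2-en-1-yl)benzoate, via cyclohexadiene cycloadduct 18 (not isolated), via bis(trimethylsilyl) ether 19 (not isolated)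
Conditions: 17 (2.5 equiv), toluene, 110 °C, sealed tube, Ar; then aq. citric acid, THF, rt
Reagents that add atoms: none
Why: Diels–Alder cycloaddition of an electron-rich 1-alkoxy-1,3-bis(silyloxy)butadiene with an acetylenic ester followed by aromatisation, the known route from such dienes and alkynoates to resorcylates, applied here to a 3-aryloxy alkynoate. The diene reacts through its s-cis conformer, which the C2 prenyl group favours; its nucleophilic terminus C4 bonds to the alkynoate β-carbon and the ketene acetal carbon C1 to the α-carbon, giving cyclohexa-1,4-diene 18. Ring A is therefore closed by a [4+2] cycloaddition, probably highly asynchronous, and a Michael addition followed by ring closure would lead to the same 18. Loss of methanol from the mixed ketal carbon and the C4 hydrogen (formal 1,4-elimination) aromatises 18 to bis(silyl ether) 19, and mild aqueous acid removes both silyl groups. No stereocentre survives, since the two stereocentres of 18 and the enol ether geometries of 17 are erased on aromatisation. The step needs one regiochemistry, and both alkyne substituents enforce it: the ester and the aryloxy oxygen each make the oxygen-bearing β-carbon the electrophilic end, which pairs with the largest HOMO coefficient at C4 of the diene. The prenyl, allyl and chromene olefins are unactivated and should not compete, and the excess of diene allows for its thermal and hydrolytic lability.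

Step 11
Reactants: 20 allyl 2-{[5,8-bis(allyloxy)-2,2-dimethyl-2H-chromen-6-yl]oxy}-4,6-dihydroxy-3,5-bis(3-methylbut-2-en-1-yl)benzoate
Product: 21 2-[(5,8-dihydroxy-2,2-dimethyl-2H-chromen-6-yl)oxy]-4,6-dihydroxy-3,5-bis(3-methylbut-2-en-1-yl)benzoic acid
Conditions: Pd(PPh3)4 (10 mol%), morpholine (10 equiv), THF, rt, Ar; pH 4 buffer work-up
Reagents that add atoms: none
Why: Tsuji–Trost deallylation: zerovalent palladium ionises the allyl ester and both aryl allyl ethers to π-allyl palladium complexes that morpholine captures. The reaction is neutral, is indifferent to the steric shielding of the 2,6-disubstituted ester, and leaves the C-prenyl groups and the cyclic tertiary chromene ether alone. Hydroquinone 21 is kept under argon and used at once.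

Step 12
Reactants: 21 2-[(5,8-dihydroxy-2,2-dimethyl-2H-chromen-6-yl)oxy]-4,6-dihydroxy-3,5-bis(3-methylbut-2-en-1-yl)benzoic acid
Product: 23 garcinisidone E, via O-acylisourea 22 (not isolated)
Conditions: DCC (1.5 equiv), DMAP (cat.), THF, 0.002 M, 0 °C to rt, Ar
Reagents that add atoms: none
Why: Carbodiimide lactonisation (Steglich type) of a 2-(2-hydroxyaryloxy)benzoic acid, the customary closure of depsidones: the acid forms O-acylisourea 22, which is attacked by the chromene C5 hydroxyl, the only hydroxyl able to reach the carboxyl carbon (7-exo-trig acyl transfer). High dilution disfavours intermolecular esterification, and neither acid nor alkoxide touches the prenyl groups or the new lactone.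

## Compound list

1 | 2,4,5-trihydroxybenzaldehyde | O=Cc1cc(O)c(O)cc1O | starting material
2 | 3-methylbut-2-enal | CC(C)=CC=O | starting material
3 | 2,5-dihydroxy-3-(3-methylbut-2-en-1-ylidene)-4-oxocyclohexa-1,5-diene-1-carbaldehyde (ortho-quinone methide, not isolated, exocyclic geometry undefined) | O=CC1=C(O)C(=CC=C(C)C)C(=O)C(O)=C1 | intermediate
4 | 5,8-dihydroxy-2,2-dimethyl-2H-chromene-6-carbaldehyde | O=Cc1cc(O)c2OC(C)(C)C=Cc2c1O | intermediate
5 | 5,8-bis(allyloxy)-2,2-dimethyl-2H-chromene-6-carbaldehyde | O=Cc1cc(OCC=C)c2OC(C)(C)C=Cc2c1OCC=C | intermediate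
6 | 5,8-bis(allyloxy)-2,2-dimethyl-2H-chromen-6-yl formate (not isolated) | O=COc1cc(OCC=C)c2OC(C)(C)C=Cc2c1OCC=C | intermediate
7 | 5,8-bis(allyloxy)-2,2-dimethyl-2H-chromen-6-ol | Oc1cc(OCC=C)c2OC(C)(C)C=Cc2c1OCC=C | intermediate
8 | 5,8-bis(allyloxy)-6-{[(E)-1,2-dichlorovinyl]oxy}-2,2-dimethyl-2H-chromene | Cl/C=C(/Cl)Oc1cc(OCC=C)c2OC(C)(C)C=Cc2c1OCC=C | intermediate
9 | 5,8-bis(allyloxy)-6-[(chloroethynyl)oxy]-2,2-dimethyl-2H-chromene (not isolated) | ClC#COc1cc(OCC=C)c2OC(C)(C)C=Cc2c1OCC=C | intermediate
10 | lithium {[5,8-bis(allyloxy)-2,2-dimethyl-2H-chromen-6-yl]oxy}acetylide (not isolated) | [Li]C#COc1cc(OCC=C)c2OC(C)(C)C=Cc2c1OCC=C | intermediate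
11 | allyl 3-{[5,8-bis(allyloxy)-2,2-dimethyl-2H-chromen-6-yl]oxy}prop-2-ynoate | C=CCOC(=O)C#COc1cc(OCC=C)c2OC(C)(C)C=Cc2c1OCC=C | intermediate
12 | methyl acetoacetate | COC(=O)CC(C)=O | starting material
13 | prenyl bromide (1-bromo-3-methylbut-2-ene) | CC(C)=CCBr | starting material
14 | methyl 7-methyl-3-oxooct-6-enoate | COC(=O)CC(=O)CCC=C(C)C | intermediate
15 | methyl 7-methyl-2-(3-methylbut-2-en-1-yl)-3-oxooct-6-enoate (racemic) | COC(=O)C(CC=C(C)C)C(=O)CCC=C(C)C | intermediate
16 | methyl 7-methyl-2-(3-methylbut-2-en-1-yl)-3-[(trimethylsilyl)oxy]octa-2,6-dienoate (E/Z mixture at C2=C3) | COC(=O)C(CC=C(C)C)=C(O[Si](C)(C)C)CCC=C(C)C | intermediate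
17 | 1-methoxy-7-methyl-2-(3-methylbut-2-en-1-yl)-1,3-bis[(trimethylsilyl)oxy]octa-1,3,6-triene (enol ether geometries undefined) | COC(O[Si](C)(C)C)=C(CC=C(C)C)C(O[Si](C)(C)C)=CCC=C(C)C | intermediate
18 | allyl 2-{[5,8-bis(allyloxy)-2,2-dimethyl-2H-chromen-6-yl]oxy}-6-methoxy-3,5-bis(3-methylbut-2-en-1-yl)-4,6-bis[(trimethylsilyl)oxy]cyclohexa-1,4-diene-1-carboxylate (not isolated, racemic diastereomer mixture) | COC1(O[Si](C)(C)C)C(CC=C(C)C)=C(O[Si](C)(C)C)C(CC=C(C)C)C(Oc2cc(OCC=C)c3OC(C)(C)C=Cc3c2OCC=C)=C1C(=O)OCC=C | intermediate
19 | allyl 2-{[5,8-bis(allyloxy)-2,2-dimethyl-2H-chromen-6-yl]oxy}-3,5-bis(3-methylbut-2-en-1-yl)-4,6-bis[(trimethylsilyl)oxy]benzoate (not isolated) | C=CCOC(=O)c1c(O[Si](C)(C)C)c(CC=C(C)C)c(O[Si](C)(C)C)c(CC=C(C)C)c1Oc1cc(OCC=C)c2OC(C)(C)C=Cc2c1OCC=C | intermediate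
20 | allyl 2-{[5,8-bis(allyloxy)-2,2-dimethyl-2H-chromen-6-yl]oxy}-4,6-dihydroxy-3,5-bis(3-methylbut-2-en-1-yl)benzoate | C=CCOC(=O)c1c(O)c(CC=C(C)C)c(O)c(CC=C(C)C)c1Oc1cc(OCC=C)c2OC(C)(C)C=Cc2c1OCC=C | intermediate
21 | 2-[(5,8-dihydroxy-2,2-dimethyl-2H-chromen-6-yl)oxy]-4,6-dihydroxy-3,5-bis(3-methylbut-2-en-1-yl)benzoic acid | OC(=O)c1c(O)c(CC=C(C)C)c(O)c(CC=C(C)C)c1Oc1cc(O)c2OC(C)(C)C=Cc2c1O | intermediate
22 | O-acylisourea from the carboxyl group of 21 and N,N'-dicyclohexylcarbodiimide (not isolated) | O=C(OC(=NC1CCCCC1)NC1CCCCC1)c1c(O)c(CC=C(C)C)c(O)c(CC=C(C)C)c1Oc1cc(O)c2OC(C)(C)C=Cc2c1O | intermediate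
23 | garcinisidone E | CC(C)=CCc1c(O)c(CC=C(C)C)c2c(c1O)C(=O)Oc1c(cc(O)c3c1C=CC(C)(C)O3)O2 | target

## Step count and least certain steps

Total: 12 steps. Longest linear sequence: 8 steps (1, 4, 5, 7, 8, 11, 20, 21, 23); the diene branch from 12 contributes 4 steps before the union.

**Step 10 (key step).** The 3-aryloxy alkynoate is a push–pull alkyne and a weaker dienophile than a simple alkynoate, and the diene carries substituents at C2 and C4. The cycloaddition may therefore be slower than thermal decay of the diene (silyl migration, hydrogen shifts, adventitious hydrolysis), or the reaction may stop after the first carbon–carbon bond without ring closure. Fallback: make the same two ring bonds stepwise by polar chemistry, setting out from keto ester 15 and alkynoate 11.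
- The dianion of 15 (NaH, then n-BuLi, THF, −78 °C) would add through C4 to the β-carbon of 11 and give, after protonation, the open-chain adduct 1-allyl 7-methyl 3-{[5,8-bis(allyloxy)-2,2-dimethyl-2H-chromen-6-yl]oxy}-4,6-bis(3-methylbut-2-en-1-yl)-5-oxohept-2-enedioate F1.
- A non-nucleophilic base (LiHMDS, 2.2 equiv, THF) would then close ring A by Dieckmann-type attack of the extended enolate carbon next to the allyl ester on the methyl ester. Loss of methanol and tautomerisation return the route to 20.

**Step 5.** The acylation of acetylide 10 may be spoiled by double addition of the acetylide to the chloroformate or to the product. The acetylide may decompose thermally if the acylation needs warming, or n-butyllithium may metalate an allyl ether or the ring position between two oxygens. Fallback, setting out from 8: acetylide 10 would be quenched with methanol at −78 °C and the terminal ynol ether 5,8-bis(allyloxy)-6-(ethynyloxy)-2,2-dimethyl-2H-chromene F2 isolated. The allyl carboxylate would then be installed by copper-catalysed carboxylative coupling (CO2 at 1 atm, allyl chloride, K2CO3, (IPr)CuCl cat., DMF, 60 °C; IPr = 1,3-bis(2,6-diisopropylphenyl)imidazol-2-ylidene), returning to the route at 11.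

**Step 12 (with step 11).** The seco acid is a free hydroquinone and a very electron-rich salicylic acid. It may oxidise in air before closure, or lose CO2 through its keto tautomer. It may also esterify intermolecularly, or the hindered O-acylisourea may rearrange to an N-acylurea faster than the ring closes. Fallback, setting out from 20: mask the ring A phenols before the allyl groups are removed.
- TBSOTf and 2,6-lutidine would give the bis(tert-butyldimethylsilyl) ether of 20, F3.
- Pd(PPh3)4 and morpholine would give the bis(silyl) seco acid F4, which cannot tautomerise to a keto form and has no hydrogen bond tying up the carboxyl group.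
- DCC and DMAP at high dilution would give the bis(silyl) depsidone F5.
- HF·pyridine in THF at 0 °C would remove the silyl groups and return the route at 23.

**Step 1.** The hydroxyhydroquinone 1 may be degraded oxidatively under the hot amine-salt conditions, and the aldehyde-deactivated ring may condense too slowly with the enal, so that self-condensation of 2 takes over. Fallback, setting out from 1: build the pyran in two stages. The most acidic 4-hydroxyl would be alkylated selectively with 3-chloro-3-methylbut-1-yne (DBU, CuCl2 cat., MeCN, 0 °C) to give 2,5-dihydroxy-4-[(2-methylbut-3-yn-2-yl)oxy]benzaldehyde F6. Heating F6 in xylene at 140 °C would bring about aromatic propargyl Claisen rearrangement to C3, hydrogen shift and oxa-6π electrocyclisation, returning to the route at 4.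

## Further compounds

F1 | step 10 | 1-allyl 7-methyl 3-{[5,8-bis(allyloxy)-2,2-dimethyl-2H-chromen-6-yl]oxy}-4,6-bis(3-methylbut-2-en-1-yl)-5-oxohept-2-enedioate (isomer mixture) | COC(=O)C(CC=C(C)C)C(=O)C(CC=C(C)C)C(Oc1cc(OCC=C)c2OC(C)(C)C=Cc2c1OCC=C)=CC(=O)OCC=C
F2 | step 5 | 5,8-bis(allyloxy)-6-(ethynyloxy)-2,2-dimethyl-2H-chromene | C#COc1cc(OCC=C)c2OC(C)(C)C=Cc2c1OCC=C
F3 | step 12 | allyl 2-{[5,8-bis(allyloxy)-2,2-dimethyl-2H-chromen-6-yl]oxy}-4,6-bis[(tert-butyldimethylsilyl)oxy]-3,5-bis(3-methylbut-2-en-1-yl)benzoate | C=CCOC(=O)c1c(O[Si](C)(C)C(C)(C)C)c(CC=C(C)C)c(O[Si](C)(C)C(C)(C)C)c(CC=C(C)C)c1Oc1cc(OCC=C)c2OC(C)(C)C=Cc2c1OCC=C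
F4 | step 12 | 4,6-bis[(tert-butyldimethylsilyl)oxy]-2-[(5,8-dihydroxy-2,2-dimethyl-2H-chromen-6-yl)oxy]-3,5-bis(3-methylbut-2-en-1-yl)benzoic acid | OC(=O)c1c(O[Si](C)(C)C(C)(C)C)c(CC=C(C)C)c(O[Si](C)(C)C(C)(C)C)c(CC=C(C)C)c1Oc1cc(O)c2OC(C)(C)C=Cc2c1O
F5 | step 12 | garcinisidone E bis(tert-butyldimethylsilyl) ether (both ring A hydroxyls silylated) | CC(C)=CCc1c(O[Si](C)(C)C(C)(C)C)c(CC=C(C)C)c2c(c1O[Si](C)(C)C(C)(C)C)C(=O)Oc1c(cc(O)c3c1C=CC(C)(C)O3)O2
F6 | step 1 | 2,5-dihydroxy-4-[(2-methylbut-3-yn-2-yl)oxy]benzaldehyde | O=Cc1cc(O)c(OC(C)(C)C#C)cc1O
A1 | alternative 1 | diallyl analogue of garcinisidone E (both prenyl groups replaced by allyl) | C=CCc1c(O)c(CC=C)c2c(c1O)C(=O)Oc1c(cc(O)c3c1C=CC(C)(C)O3)O2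
A2 | alternative 1 | bis(allyl ether) of the ring A hydroxyls of the depsidone lacking both ring A side chains | c1c(OCC=C)cc2c(c1OCC=C)C(=O)Oc1c(cc(O)c3c1C=CC(C)(C)O3)O2
A3 | alternative 2 | garcinisidone E protected as two ring A allyl carbonates and one ring B allyl ether | CC(C)=CCc1c(OC(=O)OCC=C)c(CC=C(C)C)c2c(c1OC(=O)OCC=C)C(=O)Oc1c(cc(OCC=C)c3c1C=CC(C)(C)O3)O2
A4 | alternative 2 | pyranoxanthone with the substituents of A3 (xanthone carbonyl in place of the lactone) | CC(C)=CCc1c(OC(=O)OCC=C)c(CC=C(C)C)c2c(c1OC(=O)OCC=C)C(=O)c1c(cc(OCC=C)c3c1C=CC(C)(C)O3)O2
A5 | alternative 3 | methyl 2-{[4-(tert-butyldimethylsilyloxy)-5-hydroxy-8-methoxy-2,2-dimethylchroman-6-yl]oxy}-4,6-bis(methoxymethoxy)-3,5-bis(3-methylbut-2-en-1-yl)benzoate (racemic) | COC(=O)c1c(OCOC)c(CC=C(C)C)c(OCOC)c(CC=C(C)C)c1Oc1cc(OC)c2OC(C)(C)CC(O[Si](C)(C)C(C)(C)C)c2c1O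
A6 | alternative 3 | pentacarbonyl{methoxy[4-(tert-butyldimethylsilyloxy)-2,2-dimethyl-3,4-dihydro-2H-pyran-6-yl]carbene}chromium (racemic) | COC(=[Cr](=C=O)(=C=O)(=C=O)(=C=O)=C=O)C1=CC(O[Si](C)(C)C(C)(C)C)CC(C)(C)O1
A7 | alternative 3 | methyl 2-(ethynyloxy)-4,6-bis(methoxymethoxy)-3,5-bis(3-methylbut-2-en-1-yl)benzoate | COC(=O)c1c(OCOC)c(CC=C(C)C)c(OCOC)c(CC=C(C)C)c1OC#C
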